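Readings and results were computed from invented constants.

**The product.** L is what is asked for, so I begin with the concentration its rate follows.

| flask | X | E | Z | temperature | remark | time |
|---|---|---|---|---|---|---|
| elm | 17 mM | 2 equiv | 1.2 mM | 58 °C | run made earlier |  |
| cedar | 26 mM | 2 equiv | 1.2 mM | 74 °C | run made earlier |  |
| alder | 12 mM | 2 equiv | 1.8 mM | 58 °C | run made earlier |  |
| grey | 12 mM | 2.00 equiv | 1.20 mM | 50 °C |  | 40 min |
| amber | 12 mM | 2.00 equiv | 1.20 mM | 80 °C |  | 40 min |
| teal | 12 mM | 2.00 equiv | 1.20 mM | 65 °C |  | 40 min |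
| green | 12 mM | 2.00 equiv | 1.20 mM |  | at 50 °C until 12 min, from then on at 80 °C | 40 min |

| run | time / min | L / % |
|---|---|---|
| elm | 2.00 | 2 |
| elm | 4.00 | 7 |
| elm | 6.00 | 8 |
| elm | 12.0 | 18 |
| elm | 25.0 | 46 |
| cedar | 1.50 | 10 |
| cedar | 3.00 | 28 |
| cedar | 5.00 | 45 |
| cedar | 6.00 | 53 |
| cedar | 8.00 | 64 |
| alder | 5.00 | 6 |
| alder | 10.0 | 9 |
| alder | 15.0 | 17 |
| alder | 20.0 | 24 |
| alder | 25.0 | 30 |

(scatter of a reading: 2 percentage points)



- the flask with the highest amount of L, in percent of the X charged ("all alike" if they lie within 1.5 percentage points) (grey / amber / teal / green / all alike)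
- final L, as a percentage of the X charged, in grey
- final L, as a percentage of the X charged, in amber
- final L, as a percentage of the X charged, in teal
- final L, as a percentage of the X charged, in green

**The order.** I take the share of X not yet turned into L and read its fall as a first-order rate from each last reading. At 58 °C, elm gives 0.0246 min⁻¹ and alder 0.0143 min⁻¹, a ratio of 1.72. A first-order rate in X does not change with the charge of X, and this ratio, as read, stands above one. Elm has 1.42 times alder's E and alder has 1.50 times elm's Z, and these runs cannot part the two. I choose E and scale each rate with its charge.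

**The clock.** Cedar's own rate at 74 °C reads 0.128 min⁻¹. Scaled to 12 mM of X, elm gives 0.0174 min⁻¹ and cedar gives 0.0589 min⁻¹. Carrying the same factor per degree on to 80 °C gives 0.0931 min⁻¹. From this I get the hot half-time, a pseudo-first-order half-life of the unfinished share, 7.44 min.

**Turned round.** Could green draw level with amber? I count its cold stretch as giving nothing, so it has 28.0 min hot. With amber taken as finished, green's unfinished share would have to fall below the margin of 1.5 percentage points in that time, which needs a half-time of 4.62 min. The reckoned one is longer, 7.44 min. I therefore expect amber at 97.6 % and green at 92.6 %, with amber ahead.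

**The forecast.** It names amber, with grey 25 %, amber 95 % (from 82 % to 100 %), teal 70 % and green 91 %, saying of green “so it trails amber slightly”. My figures for amber and green both stand higher than its own.

**The flasks.**

    G + Z → D (k = 0.0490 M⁻¹ s⁻¹, Ea = 55.0 kJ mol⁻¹)
    X → G (k = 0.00110 s⁻¹, Ea = 100 kJ mol⁻¹)
    X + L → Q (k = 0.0300 M⁻¹ s⁻¹, Ea = 70.0 kJ mol⁻¹)
    E + G → L (k = 0.00880 M⁻¹ s⁻¹, Ea = 79.0 kJ mol⁻¹)
    (constants at 50 °C)

Amber gives 89.4 %, green 86.0 %, teal 67.4 % and grey 23.0 %, so amber leads green by 3.4 points. At 40.0 min, G, the species on the way to L, stands at 4.55 % in green and 1.64 % in amber. Green read at 15.0 min holds 61.9 % of G, and the half-time brings that to 6.03 % by 40.0 min, against the 4.55 % found. Amber's 10.2 % of G at 20.0 min comes by the same half-time to 1.59 %, and the flask shows 1.64 %.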